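The trap here is to read the Z column as a first-order decay. At a given rate constant, such a decay takes the same percentage from any charge.

| flask | Z | L | remark | time |
|---|---|---|---|---|
| beta | 0.050 M | 0.040 M | run made earlier |  |
| gamma | 0.050 M | 0.090 M | run made earlier |  |
| eta | 0.025 M | 0.060 M | run made earlier |  |
| flask | 0.050 M | 0.0600 M |  | 12 min |

- beta (time / min: Q / %, Z / %, G / %): 0.500: 0, 99.6, 0; 1.33: 1.6, 96.3, 0.6; 2.50: 5.3, 92.7, 0; 4.00: 5.6, 87.7, 1.3; 6.00: 11.5, 79.6, 0; 8.00: 18.3, 75.3, 1.5
- gamma (time / min: Q / %, Z / %, G / %): 0.500: 0, 97.2, 0; 1.33: 0.9, 95.9, 0.3; 2.50: 7.0, 91.2, 1.4; 4.00: 10.3, 85.9, 0; 6.00: 16.2, 78.6, 0; 8.00: 23.5, 71.7, 1.5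
- eta (time / min: Q / %, Z / %, G / %): 0.500: 0.7, 96.0, 0; 1.00: 2.1, 95.2, 0; 2.00: 6.5, 84.6, 0; 4.00: 17.5, 73.9, 0.3; 8.00: 41.9, 45.5, 2.1

(scatter of a reading: 1 percentage point)

- percent here means Z units held: one G counts as two
- Z is a solid; its amount is given per volume of the solution
- what was read earlier has a scatter of 1 percentage point, one standard deviation
- at the start none of Z is in solution
- as a choice and as an amount asked, Z means what is still solid

* the species in which most of what was charged as Z, at 12 min sits (G / Q / Z)
* the largest share itself, whichever of these holds it, in percent of the Z charged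

But by 8.00 min the eta run, charged with half the Z of the beta run, has lost 54.5 % of its solid, and beta has lost 24.7 %. In amounts the two are close, 0.0136 M and 0.0123 M, so I count the solid in molar rather than in percent.

The eta run loses 0.00163 M min⁻¹ on average up to 4.00 min and 0.00170 M min⁻¹ up to 8.00 min. I freeze the second figure and call it the drain, the amount of solid lost per minute from each litre of solution, a zero-order rate. Beta reads 0.00154 M min⁻¹ and gamma 0.00177 M min⁻¹, but eta has the L of this flask, 0.0600 M, so I use eta's value.

For this flask at 12 min:

solid left = 1 − drain × time / Z charged = 59.1 %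

The other forms together can then hold 40.9 %, less than the solid, so I expect Z to hold the largest share.

The forecast takes the same view: “The solid disappears at a steady absolute rate.” It uses 0.00165 M/min where I use 0.00170 M min⁻¹, and it gives Z at 60 %, within 56 % to 64 %.

The flask gives Z at 58.4 %, with Q at 30.5 % and G at 6.15 %, inside the forecast's range.

    Z ⇌ X, rate k1*(cs1 - [X]) while solid is left; crystals form when [X] > cs1 (solubility = 18.0 mM, k = 0.100 min⁻¹)
    X + L → Q (k = 14.0 M⁻¹ min⁻¹)
    Z + Q → G (k = 0.490 M⁻¹ min⁻¹)

In this flask X, the dissolved Z, is made 1.04 times as fast as it is used up at 5.88 min and 1.05 times at 12.0 min, each step taken net. At 12.0 min it stands at 0.00246 M, far below the 18 mM in the rate of going into solution, and that rate is then 0.00155 M min⁻¹, against 0.00180 M min⁻¹ at the start, when none of Z is in solution.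

The second neighbour has the same L but 0.030 M of Z, and there the drain gives 1 − drain × time / Z charged = 32.0 % solid. Computed, that flask holds 33.4 % as Z, and Q holds more than that, 53.6 %.

Readings and results come from a simulation on assumed constants, and the scatter is random.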